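Everything rests on disconnecting the butenolide olefin C8=C9 (cembrane numbering), the one bond shared by the five-membered lactone (O, C19, C8, C9, C10) and the 14-membered carbocycle. C8 with C7, C6 and C5 is read as a cyclobutene, carried as the cyclobut-1-enecarboxylate of the C10 vinyl carbinol. One ruthenium-catalysed ring-opening/ring-closing metathesis cascade forms C8=C9, relays the carbene through the opened four-membered ring to C5 and closes the macrocycle onto an isopropenyl group, so both bridged rings arise from a precursor without a macrocycle. A singlet-oxygen ene reaction then shifts the new C4=C5 olefin into the C4 methylene/C5 hydroperoxide. C10 comes from (R)-epichlorohydrin, C1/C14 from a catalyst-controlled allylboration/lactonisation.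

Key step: step 10

Numbering: cembrane numbering of the target is used throughout. C1 is the ring CH of the α-methylene lactone (it carries C15); C2 and C3 are CH2; C4 carries the exocyclic methylene; C5 is CH–OOH; C6 and C7 are CH2; C8/C9 are the butenolide α-carbon/β-CH; C10 is the butenolide CH–O; C11 is CH2; C12=C13 is the (E)-olefin with methyl on C12; C14 is the lactone CH–O; C19 is the butenolide carbonyl. 5β corresponds to 5R.

Assumption: 9, 11, (R)-TRIP and the iodomethyl pinacol boronate are taken as catalogue chemicals; 9 polymerises on storage and is used fresh.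

Step 1
Reactants: 1 (R)-epichlorohydrin
Product: 2 (R)-1-chloro-5-(trimethylsilyl)pent-4-yn-2-ol
Conditions: Me3SiC≡CH, n-BuLi, THF, −78 °C; BF3·OEt2; then 1, −78 °C
Reagents that add atoms: ethynyltrimethylsilane, C#C[Si](C)(C)C
Why: BF3-assisted opening of the epoxide by the lithium acetylide (Yamaguchi–Hirao alkynylation) takes place at the unsubstituted epoxide carbon, so the stereocentre of 1 is not touched and the chloride survives at low temperature.

Step 2
Reactants: 2
Product: 5 (R)-hex-1-en-5-yn-3-ol, via silylalkynyl epoxide 3 (not isolated), via silylated enynol 4 (not isolated)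
Conditions: Me3S+ I− (3.5 equiv), n-BuLi (3.3 equiv), THF, −10 °C → rt; then K2CO3, MeOH, rt
Reagents that add atoms: trimethylsulfonium iodide, C[S+](C)C.[I-]
Why: The ylide first closes the chlorohydrin to epoxide 3 (intramolecular Williamson reaction), then opens 3 at its CH2 terminus, and the sulfonium betaine eliminates dimethyl sulfide (sulfonium-ylide homologation of an epoxide to an allylic alcohol), so the C–O bond at the stereocentre is never broken and the R configuration (future C10) is retained; methanolysis then cleaves the alkynyl C–Si bond.

Step 3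
Reactants: 5
Product: 7 (2E,5R)-3-methylhepta-2,6-diene-1,5-diol, via alkenylalane 6 (not isolated)
Conditions: AlMe3 (3 equiv), Cp2ZrCl2 (0.25 equiv), CH2Cl2, 0 °C → rt; then n-BuLi, (CH2O)n, THF, −78 °C → rt
Reagents that add atoms: trimethylaluminium, C[Al](C)C; paraformaldehyde (as formaldehyde), C=O
Why: Negishi zirconium-catalysed carboalumination adds methyl and aluminium syn across the terminal alkyne with methyl on the internal carbon, and the derived alanate is hydroxymethylated with retention, which fixes the (E)-trisubstituted C12=C13 olefin; the hydroxyl is carried as its aluminium alkoxide and the carbinol centre is untouched.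

Step 4
Reactants: 7
Product: 8 (2E,5R)-5-hydroxy-3-methylhepta-2,6-dienal
Conditions: TEMPO (10 mol %), PhI(OAc)2 (1.1 equiv), CH2Cl2, rt
Reagents that add atoms: none
Why: The oxoammonium (TEMPO/PhI(OAc)2) oxidation is strongly selective for the primary allylic alcohol over the secondary one and should give the enal without touching the olefin geometry or the C10 centre.

Step 5
Reactants: 8 (2E,5R)-5-hydroxy-3-methylhepta-2,6-dienal; 9 cyclobut-1-ene-1-carboxylic acid
Product: 10 (3R,5E)-5-methyl-7-oxohepta-1,5-dien-3-yl cyclobut-1-ene-1-carboxylate
Conditions: DCC, DMAP (cat.), CH2Cl2, 0 °C → rt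
Reagents that add atoms: none
Why: Steglich esterification acylates the secondary allylic alcohol under neutral conditions with retention at C10 and installs the cyclobutene that later supplies C8, C7, C6 and C5.

Step 6
Reactants: 11 4-bromo-2-methylbut-1-ene
Product: 12 2-methylhex-1-en-5-yne
Conditions: LiC≡CH·H2NCH2CH2NH2, DMSO, 10 °C → rt
Reagents that add atoms: lithium acetylide ethylenediamine complex, [Li]C#C.NCCN
Why: SN2 alkylation of the acetylide by the primary bromide in DMSO should outrun elimination and gives the volatile enyne, which is isolated by distillation.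

Step 7
Reactants: 12
Product: 13 methyl 6-methylhept-6-en-2-ynoate
Conditions: n-BuLi, THF, −78 °C; ClCO2Me, −78 °C → 0 °C
Reagents that add atoms: methyl chloroformate, COC(=O)Cl
Why: Deprotonation of the terminal alkyne and C-acylation of the lithium acetylide with the chloroformate is the standard route to 2-alkynoates.

Step 8
Reactants: 13
Product: 15 methyl (2Z)-6-methyl-2-[(4,4,5,5-tetramethyl-1,3,2-dioxaborolan-2-yl)methyl]hepta-2,6-dienoate, via aluminoacrylate 14 (not isolated)
Conditions: i-Bu2AlH, HMPA, THF, 0 °C; then ICH2Bpin, 0 °C → rt
Reagents that add atoms: 2-(iodomethyl)-4,4,5,5-tetramethyl-1,3,2-dioxaborolane, ICB1OC(C)(C)C(C)(C)O1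
Why: Syn 1,4-hydroalumination of the ynoate by the i-Bu2AlH–HMPA complex places H and Al cis, and alkylation of the α-aluminoacrylate with the iodomethylboronate proceeds with retention, which fixes the side chain trans to CH2B as the anti-selective allylboration requires.

Step 9
Reactants: 10 (3R,5E)-5-methyl-7-oxohepta-1,5-dien-3-yl cyclobut-1-ene-1-carboxylate; 15 methyl (2Z)-6-methyl-2-[(4,4,5,5-tetramethyl-1,3,2-dioxaborolan-2-yl)methyl]hepta-2,6-dienoate
Product: 17 (3R,5E)-5-methyl-6-[(2S,3R)-4-methylidene-3-(3-methylbut-3-en-1-yl)-5-oxooxolan-2-yl]hexa-1,5-dien-3-yl cyclobut-1-ene-1-carboxylate, via borate adduct 16 (not isolated)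
Conditions: (R)-TRIP [(R)-3,3'-bis(2,4,6-triisopropylphenyl)-1,1'-binaphthyl-2,2'-diyl hydrogen phosphate] (10 mol %), 4 Å molecular sieves, toluene, −30 °C → rt; then PPTS (cat.), CH2Cl2, rt
Reagents that add atoms: none
Why: Chiral-phosphoric-acid-catalysed allylboration through a closed chair transition state followed by lactonisation (tandem allylboration/lactonisation): the boronate geometry puts the side chain equatorial and enforces the anti, hence trans-lactone, relation of C1 and C14, while (R)-TRIP, the antipode expected from the established facial model of this catalysis, should direct the allyl unit to the Re face of the enal and so set 14S and 1R independently of the remote C10 centre.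

Step 10
Reactants: 17
Product: 18 ovatodiolide [(1R,10R,14S), 4E,12E]
Conditions: second-generation Grubbs catalyst RuCl2(=CHPh)(PCy3)(H2IMes) (15 mol %, in portions), toluene (1 mM), 80 °C
Reagents that add atoms: none
Why: The ruthenium alkylidene loads on the monosubstituted vinyl group at C9, adds across the strained cyclobutene C=C held close by the ester at the C10 oxygen and cycloreverts, which forms the C8=C9 bond, opens the four-membered ring and leaves the carbene on C5; this carbene then closes onto the isopropenyl group to form C4=C5 with loss of ethylene. The closest known reaction type is tandem ring-opening/ring-closing metathesis (ring-rearrangement metathesis) of cyclobutenes, combined with ring-closing metathesis of α-substituted acrylic esters of allylic alcohols to butenolides. The butenolide closes as a five-membered ring through the metallacyclobutane that joins C9 to the carboxyl-bearing cyclobutene carbon (the other regiochemistry would require an eight-membered ring), and the 14-membered carbocycle closes by macrocyclic ring-closing metathesis at high dilution. No stereocentre is formed; the butenolide olefin is cis by ring constraint, and C4=C5 is expected as the E isomer, the less strained geometry in the bridged macrocycle. The step needs site selectivity among five olefins and ring closure in preference to oligomerisation, which should be secured by release of cyclobutene strain, by the low reactivity of the acrylate-type methylene lactone and of the trisubstituted C12=C13 olefin towards the catalyst, by the reluctance of cyclobutene-1-carboxylic esters to homopolymerise and by dilution.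

Step 11
Reactants: 18
Product: 19 4-methylene-5β-hydroperoxyovatodiolide [(1R,5R,10R,14S)]
Conditions: O2, tetraphenylporphyrin (cat.), visible light (hν), CH2Cl2, −20 °C, stopped at one equivalent of O2 uptake
Reagents that add atoms: dioxygen, O=O
Why: Schenck ene reaction: electrophilic singlet oxygen should select C4=C5, the only electron-rich olefin (C12=C13 is deactivated by the allylic and homoallylic acyloxy groups and the other three are conjugated to carbonyls); the cis effect directs hydrogen abstraction to the C4 methyl on the disubstituted side of the E-olefin, so oxygen is delivered suprafacially to C5 from the exposed outer face of the macrocyclic olefin, expected to give 5β, and the C4-hydroperoxy C5=C6 regioisomer, the expected by-product, is removed by chromatography.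

Compound list
1 | (R)-epichlorohydrin [(R)-2-(chloromethyl)oxirane] | ClC[C@H]1CO1 | starting material
2 | (R)-1-chloro-5-(trimethylsilyl)pent-4-yn-2-ol | ClC[C@H](O)CC#C[Si](C)(C)C | intermediate
3 | (R)-trimethyl[3-(oxiran-2-yl)prop-1-yn-1-yl]silane (not isolated) | C1O[C@@H]1CC#C[Si](C)(C)C | intermediate
4 | (R)-6-(trimethylsilyl)hex-1-en-5-yn-3-ol (not isolated) | C=C[C@H](O)CC#C[Si](C)(C)C | intermediate
5 | (R)-hex-1-en-5-yn-3-ol | C=C[C@H](O)CC#C | intermediate
6 | dimethylaluminium alkoxide of (R,E)-1-(dimethylalumanyl)-2-methylhexa-1,5-dien-4-ol (not isolated) | C=C[C@H](O[Al](C)C)C/C(C)=C/[Al](C)C | intermediate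
7 | (2E,5R)-3-methylhepta-2,6-diene-1,5-diol | C=C[C@H](O)C/C(C)=C/CO | intermediate
8 | (2E,5R)-5-hydroxy-3-methylhepta-2,6-dienal | C=C[C@H](O)C/C(C)=C/C=O | intermediate
9 | cyclobut-1-ene-1-carboxylic acid | OC(=O)C1=CCC1 | starting material
10 | (3R,5E)-5-methyl-7-oxohepta-1,5-dien-3-yl cyclobut-1-ene-1-carboxylate | C=C[C@H](OC(=O)C1=CCC1)C/C(C)=C/C=O | intermediate
11 | 4-bromo-2-methylbut-1-ene | C=C(C)CCBr | starting material
12 | 2-methylhex-1-en-5-yne | C=C(C)CCC#C | intermediate
13 | methyl 6-methylhept-6-en-2-ynoate | C=C(C)CCC#CC(=O)OC | intermediate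
14 | methyl (2E)-2-(diisobutylalumanyl)-6-methylhepta-2,6-dienoate (not isolated) | C=C(C)CC/C=C(/[Al](CC(C)C)CC(C)C)C(=O)OC | intermediate
15 | methyl (2Z)-6-methyl-2-[(4,4,5,5-tetramethyl-1,3,2-dioxaborolan-2-yl)methyl]hepta-2,6-dienoate | C=C(C)CC/C=C(/CB1OC(C)(C)C(C)(C)O1)C(=O)OC | intermediate
16 | methyl (3R,4S,5E,8R)-8-(cyclobut-1-ene-1-carbonyloxy)-6-methyl-2-methylidene-3-(3-methylbut-3-en-1-yl)-4-[(4,4,5,5-tetramethyl-1,3,2-dioxaborolan-2-yl)oxy]deca-5,9-dienoate (not isolated) | C=C[C@H](OC(=O)C1=CCC1)C/C(C)=C/[C@H](OB1OC(C)(C)C(C)(C)O1)[C@H](CCC(C)=C)C(=C)C(=O)OC | intermediate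
17 | (3R,5E)-5-methyl-6-[(2S,3R)-4-methylidene-3-(3-methylbut-3-en-1-yl)-5-oxooxolan-2-yl]hexa-1,5-dien-3-yl cyclobut-1-ene-1-carboxylate | C=C[C@H](OC(=O)C1=CCC1)C/C(C)=C/[C@@H]1OC(=O)C(=C)[C@H]1CCC(C)=C | intermediate
18 | ovatodiolide [(1R,10R,14S), 4E,12E] | C=C1C(=O)O[C@H]2/C=C(\C)C[C@@H]3C=C(CC/C=C(\C)CC[C@H]12)C(=O)O3 | intermediate
19 | 4-methylene-5β-hydroperoxyovatodiolide [(1R,5R,10R,14S)] | C=C1C(=O)O[C@H]2/C=C(\C)C[C@@H]3C=C(CC[C@@H](OO)C(=C)CC[C@H]12)C(=O)O3 | target

Total step count: 11. Longest linear sequence: 8 steps (1, 2, 3, 4, 5, 9, 10, 11).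

Steps most likely to fail

Step 10. Intermolecular metathesis may outrun macrocyclisation, the relay may stall after the butenolide-forming event, or the trisubstituted C4=C5 olefin may close with the wrong geometry. The fallback uncouples the cascade and sets out from 17. Under ethylene (second-generation Grubbs catalyst RuCl2(=CHPh)(PCy3)(H2IMes), CH2Cl2, 40 °C) the sequence should stop after ring opening and butenolide closure, the C5 carbene being capped by ethylene, to give the butenolide triene F1, which is isolated. The 14-membered ring is then closed in a separate ring-closing metathesis between the C5 vinyl group and the C4 isopropenyl group with the molybdenum alkylidene Mo(=CHCMe2Ph)(=N-2,6-i-Pr2C6H3)[OCMe(CF3)2]2 (benzene, high dilution), which is better suited to trisubstituted olefins. The route is rejoined at 18.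

Step 11. Hydrogen may be abstracted from the ring CH2 at C6 instead of the C4 methyl, oxygen may be delivered to the wrong face at C5, or the C12=C13 olefin may be oxygenated as well. The fallback sets out from 18 and is regiochemically defined. mCPBA (1 equiv, NaHCO3, CH2Cl2, 0 °C) epoxidises the same electron-rich olefin to the 4,5-epoxide F2. Me3SiOTf/2,6-lutidine (toluene, −78 °C) isomerises the trisubstituted epoxide, by ionisation at the tertiary C4 and loss of a methyl proton, to the exocyclic-methylene silyl ether F3. Desilylation (aqueous citric acid, THF) gives the allylic alcohol F4, and mesylation (MsCl, Et3N, CH2Cl2, −20 °C) gives the mesylate F5. SN2 displacement of the sulfonate with anhydrous H2O2 in Et2O inverts C5 and returns to the route at 19. Because the epoxide oxygen enters on the face a peracid or singlet oxygen prefers and C5 is inverted at the end, this is the sequence to use if direct oxygenation delivers the C5 epimer; F2 to F5 are drawn for that case.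

Step 9. The ester-deactivated boronate may add too slowly for the catalyst to control the aldehyde face, or the acid may ionise the allylic borate and scramble C14.

Further compounds
F1 | step 10 | (5R)-3-(but-3-en-1-yl)-5-{(2E)-2-methyl-3-[(2S,3R)-4-methylidene-3-(3-methylbut-3-en-1-yl)-5-oxooxolan-2-yl]prop-2-en-1-yl}furan-2(5H)-one | C=CCCC1=C[C@@H](C/C(C)=C/[C@@H]2OC(=O)C(=C)[C@H]2CCC(C)=C)OC1=O
F2 | step 11 | ovatodiolide (4S,5S)-4,5-epoxide | C=C1C(=O)O[C@H]2/C=C(\C)C[C@@H]3C=C(CC[C@@H]4O[C@@]4(C)CC[C@H]12)C(=O)O3
F3 | step 11 | (5S)-4-methylene-5-(trimethylsilyloxy)ovatodiolide | C=C1C(=O)O[C@H]2/C=C(\C)C[C@@H]3C=C(CC[C@H](O[Si](C)(C)C)C(=C)CC[C@H]12)C(=O)O3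
F4 | step 11 | (5S)-4-methylene-5-hydroxyovatodiolide | C=C1C(=O)O[C@H]2/C=C(\C)C[C@@H]3C=C(CC[C@H](O)C(=C)CC[C@H]12)C(=O)O3
F5 | step 11 | (5S)-4-methylene-5-(methanesulfonyloxy)ovatodiolide | C=C1C(=O)O[C@H]2/C=C(\C)C[C@@H]3C=C(CC[C@H](OS(C)(=O)=O)C(=C)CC[C@H]12)C(=O)O3
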